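## Retrosynthetic overview

1. The last C–O bond is the C-14 ester: the caesium carboxylate of acid 29 opens the spiro-oxirane of lactone 14 at CH2, and one fluoride step then removes two TBS ethers and the TMSE ester.
2. Lactone half: the seven-membered lactone comes from ozonolysis of the C-2=C-3 bond of a cis-fused cyclohexadiene ester. That carbocycle comes from (S)-cryptone by Diels–Alder reaction with Danishefsky's diene (sets C-1, C-6), carbenoid epoxidation (sets C-10) and enol-triflate carbonylation (adds C-15).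
3. Acid half: the cyclohexene comes from an endo Diels–Alder reaction of a 2,4,6-trienoate with methyl vinyl ketone (sets C-6′/C-7′ cis), then acetyl → isopropyl. The trienoate comes from a Heck reaction followed by a Wittig reaction.
4. Ring order: cyclohexenone (Michael/aldol) → temporary second carbocycle (Diels–Alder) → spiro-oxirane → cleavage and relactonization to the oxepinone; the acid-half cyclohexene is made separately by Diels–Alder.

Assumption: the SMILES is taken literally – lactone half (1S,6R,7S,10R) with C-5 trans to isopropyl, acid half (6′R,7′S) with the acrylate chain cis to isopropyl, (E)-acrylate.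

Atom labels used in names: alcohol half C-1 (lactone α-CH), C-2 (lactone C=O), C-3 (OCH2), C-4=C-5 (ring alkene; C-15 = carboxyl on C-4), C-6 (ring-fusion CH), C-7 (CH–iPr), C-8, C-9, C-10 (carbinol C), C-14 (CH2O on C-10); acid half primed: C-6′ (CH bearing the acrylate chain), C-7′ (CH–iPr).

## Route

Step 1
Reactants: 1 3-methylbutanal; 2 but-3-en-2-one
Product: 4 (S)-4-isopropylcyclohex-2-en-1-one, via (S)-2-isopropyl-5-oxohexanal 3 (not isolated)
Conditions: (S)-2-(methoxydiphenylmethyl)pyrrolidine (5 mol%), ethyl 3,4-dihydroxybenzoate (20 mol%), neat, 4 °C; then LiOH, iPrOH, rt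
Reagents that add atoms: none
Why: Enamine-catalysed Michael addition to the enone on the enamine face anti to the CPh2OMe group sets the (S) centre, and base-mediated intramolecular aldol condensation closes the cyclohexenone (organocatalytic Robinson-type annulation).

Step 2
Reactants: 4 (S)-4-isopropylcyclohex-2-en-1-one; 5 (E)-1-methoxy-3-(trimethylsilyloxy)buta-1,3-diene
Product: 6 cis-fused cycloadduct (1R,2S,6S,7S), C-10 ketone, 2-OMe, C-3=C-4 silyl enol ether
Conditions: 5 (3 equiv), PhMe, BHT (cat.), 140 °C, sealed tube; non-acidic work-up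
Reagents that add atoms: none
Why: Thermal Diels–Alder reaction in which the diene adds to the enone face anti to the isopropyl group with its nucleophilic CH2 terminus on the β-carbon (C-6), so C-5 is trans to isopropyl and suprafacial addition makes H-1/H-6 cis (the endo methoxy centre is erased later).

Step 3
Reactants: 6 cis-fused cycloadduct
Product: 8 (1S,6S,7S,10R)-epoxy enone, via epoxy silyl enol ether 7 (not isolated)
Conditions: ClCH2I, MeLi·LiBr, THF, −78 °C → rt; then K2CO3, MeOH, 0 °C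
Reagents that add atoms: chloroiodomethane ClCI
Why: Chloromethyllithium (Barbier-type halomethyl carbenoid addition) attacks the ketone axially on the convex face, anti to the axial C-1–C-2 bond, and the chlorohydrin alkoxide closes to the spiro-oxirane with C-14 on the isopropyl face and O on the C-2 face (C-10 R); methanolysis of the silyl enol ether and E1cB loss of methoxide then unveil the enone.

Step 4
Reactants: 8 (1S,6S,7S,10R)-epoxy enone
Product: 9 (1S,6R,7S,10R)-dienyl triflate
Conditions: LiN(SiMe3)2, THF, −78 °C; then PhNTf2, −78 → 0 °C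
Reagents that add atoms: N-phenylbis(trifluoromethanesulfonimide) FC(F)(F)S(=O)(=O)N(c1ccccc1)S(=O)(=O)C(F)(F)F
Why: Kinetic α′-deprotonation at C-5 by the hindered amide and O-sulfonylation of the cross-conjugated dienolate (enol triflate formation) leave all stereocentres untouched.

Step 5
Reactants: 9 (1S,6R,7S,10R)-dienyl triflate
Product: 10 (1S,6R,7S,10R)-2-(trimethylsilyl)ethyl dienoate
Conditions: Pd(OAc)2 (5 mol%), PPh3, CO (1 atm), Me3SiCH2CH2OH, Et3N, DMF, 50 °C
Reagents that add atoms: carbon monoxide [C-]#[O+]; 2-(trimethylsilyl)ethanol C[Si](C)(C)CCO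
Why: Palladium-catalysed alkoxycarbonylation of the dienyl triflate (oxidative addition to zerovalent palladium, CO insertion, alcoholysis) installs C-15 as a fluoride-labile ester with the ring diene intact.

Step 6
Reactants: 10 (1S,6R,7S,10R)-2-(trimethylsilyl)ethyl dienoate
Product: 12 (1S,6R,7S,10R)-aldehyde diester, via methoxy hydroperoxide 11 (not isolated)
Conditions: O3, CH2Cl2/MeOH (5:1), NaHCO3, −78 °C; then Ac2O, Et3N, 0 °C → rt
Reagents that add atoms: ozone [O-][O+]=O; methanol CO
Why: Criegee ozonolysis of the only electron-rich alkene (C-2=C-3; C-4=C-5 is deactivated by the ester), with fragmentation to the carbonyl oxide on the alkyl side, methanol trapping and acetylative dehydration, gives the C-2 methyl ester and the C-3 aldehyde (end-differentiating ozonolysis) while the ring-derived cis geometry at C-4=C-5 is kept.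

Step 7
Reactants: 12 (1S,6R,7S,10R)-aldehyde diester
Product: 14 (1S,6R,7S,10R)-epoxy lactone, via hydroxy diester 13 (not isolated)
Conditions: NaBH4, CeCl3·7H2O, MeOH, −78 °C; then Bu2SnO (10 mol%), PhMe, 80 °C
Reagents that add atoms: none
Why: Luche 1,2-reduction of the aldehyde gives the allylic alcohol, which is held cis to C-6 and closes on the C-2 methyl ester by tin-catalysed transesterification (lactonization) to the cis-fused seven-membered lactone without touching a stereocentre.

Step 8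
Reactants: 15 (2-bromoethoxy)(tert-butyl)dimethylsilane; 16 triphenylphosphine
Product: 17 [2-(tert-butyldimethylsilyloxy)ethyl]triphenylphosphonium bromide
Conditions: MeCN, reflux
Reagents that add atoms: none
Why: SN2 alkylation of the phosphine by the primary bromide (phosphonium salt formation).

Step 9
Reactants: 17 [2-(tert-butyldimethylsilyloxy)ethyl]triphenylphosphonium bromide
Product: 20 methyl 3-(tert-butyldimethylsilyloxy)-2-(triphenylphosphoranylidene)propanoate, via silyloxyethylidene ylide 18 (not isolated), via acylphosphonium chloride 19 (not isolated)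
Conditions: NaN(SiMe3)2 (1 equiv), THF, −78 °C; ClCO2Me, −78 → 0 °C; then NaN(SiMe3)2 (1 equiv)
Reagents that add atoms: methyl chloroformate COC(=O)Cl
Why: Deprotonation to the non-stabilised ylide, C-acylation by the chloroformate and a second deprotonation give the ester-stabilised ylide (ylide acylation).

Step 10
Reactants: 21 2-bromoprop-2-en-1-ol
Product: 22 (2-bromoallyloxy)(tert-butyl)dimethylsilane
Conditions: TBSCl, imidazole, CH2Cl2, 0 °C → rt
Reagents that add atoms: tert-butyldimethylsilyl chloride CC(C)(C)[Si](C)(C)Cl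
Why: Silylation of the primary alcohol (silyl ether protection).

Step 11
Reactants: 22 (2-bromoallyloxy)(tert-butyl)dimethylsilane; 23 acrolein
Product: 24 (E)-4-[(tert-butyldimethylsilyloxy)methyl]penta-2,4-dienal
Conditions: Pd(OAc)2 (5 mol%), Bu4NCl, NaHCO3, DMF, 50 °C
Reagents that add atoms: none
Why: Mizoroki–Heck vinylation under phase-transfer (Jeffery) conditions, where syn insertion and syn β-hydride elimination give the (E)-dienal.

Step 12
Reactants: 24 (E)-4-[(tert-butyldimethylsilyloxy)methyl]penta-2,4-dienal; 20 methyl 3-(tert-butyldimethylsilyloxy)-2-(triphenylphosphoranylidene)propanoate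
Product: 25 methyl (2E,4E)-2,6-bis[(tert-butyldimethylsilyloxy)methyl]hepta-2,4,6-trienoate
Conditions: PhMe, 80 °C
Reagents that add atoms: none
Why: Wittig olefination with the α-substituted ester-stabilised ylide gives the (E)-trisubstituted enoate (chain trans to CO2Me) as expected for stabilised ylides.

Step 13
Reactants: 25 methyl (2E,4E)-2,6-bis[(tert-butyldimethylsilyloxy)methyl]hepta-2,4,6-trienoate; 2 but-3-en-2-one
Product: 26 methyl (E)-3-[(1R,6R)-6-acetyl-3-{[(tert-butyldimethylsilyl)oxy]methyl}cyclohex-2-en-1-yl]-2-{[(tert-butyldimethylsilyl)oxy]methyl}prop-2-enoate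
Conditions: 2 (3 equiv), (S)-3,3-diphenyl-1-(2-methylphenyl)tetrahydro-1H,3H-pyrrolo[1,2-c][1,3,2]oxazaborole (20 mol%), HNTf2 (16 mol%), CH2Cl2, −78 → −40 °C
Reagents that add atoms: none
Why: Chiral oxazaborolidinium-catalysed Diels–Alder reaction at the terminal diene, in which the 1-alkenyl and 3-alkyl substituents both direct the acetyl-bearing carbon next to C-6′, the endo transition state puts acetyl cis to the acrylate chain, and the (S)-catalyst screens the α-Re face of bound methyl vinyl ketone so that the (6′R,7′R) adduct forms.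

Step 14
Reactants: 26 acetyl cycloadduct
Product: 27 methyl (E)-3-[(1R,6R)-3-{[(tert-butyldimethylsilyl)oxy]methyl}-6-(prop-1-en-2-yl)cyclohex-2-en-1-yl]-2-{[(tert-butyldimethylsilyl)oxy]methyl}prop-2-enoate
Conditions: Zn, CH2Br2, TiCl4, THF/CH2Cl2, 0 °C → rt
Reagents that add atoms: dibromomethane BrCBr
Why: Takai–Lombardo methylenation (titanium–zinc methylene transfer) converts only the ketone and, being non-basic, does not epimerise the cis α-centre C-7′.

Step 15
Reactants: 27 isopropenyl ester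
Product: 28 methyl (E)-3-[(1R,6S)-3-{[(tert-butyldimethylsilyl)oxy]methyl}-6-isopropylcyclohex-2-en-1-yl]-2-{[(tert-butyldimethylsilyl)oxy]methyl}prop-2-enoate
Conditions: H2 (1 atm), RhCl(PPh3)3 (5 mol%), PhH/EtOH, rt
Reagents that add atoms: none
Why: Homogeneous hydrogenation with RhCl(PPh3)3 reduces only the 1,1-disubstituted isopropenyl group and leaves both trisubstituted alkenes, so isopropyl stays cis to the chain (the C-7′ descriptor becomes S by priority change only).

Step 16
Reactants: 28 isopropyl methyl ester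
Product: 29 (E)-3-[(1R,6S)-3-{[(tert-butyldimethylsilyl)oxy]methyl}-6-isopropylcyclohex-2-en-1-yl]-2-{[(tert-butyldimethylsilyl)oxy]methyl}prop-2-enoic acid
Conditions: Me3SnOH, ClCH2CH2Cl, 80 °C; then 5% aq HCl
Reagents that add atoms: trimethyltin hydroxide C[Sn](C)(C)O
Why: Tin-mediated neutral ester hydrolysis cleaves the methyl ester without silyl loss or epimerisation of the bis-allylic C-6′ centre.

Step 17
Reactants: 14 (1S,6R,7S,10R)-epoxy lactone; 29 bis-silylated acid
Product: 30 protected C-14 ester with free C-10 tertiary alcohol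
Conditions: Cs2CO3 (1 equiv), DMF, 70 °C
Reagents that add atoms: none
Why: SN2 ring opening of the oxirane at its primary carbon (C-14) by the caesium carboxylate forms the ester and frees the tertiary alcohol with retention at C-10.

Step 18
Reactants: 30 protected C-14 ester
Product: 31 target CNP0361406.6
Conditions: Bu4NF, AcOH (1:1), THF, 0 °C → rt
Reagents that add atoms: none
Why: Fluoride-mediated global deprotection by Si–O cleavage of both silyl ethers and β-elimination (ethene, Me3SiF) of the 2-(trimethylsilyl)ethyl ester, buffered with AcOH to spare the lactone and esters.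

## Compound list

1 | 3-methylbutanal (isovaleraldehyde) | CC(C)CC=O | starting material
2 | but-3-en-2-one (methyl vinyl ketone) | CC(=O)C=C | starting material
3 | (S)-2-isopropyl-5-oxohexanal | CC(C)[C@@H](C=O)CCC(C)=O | intermediate
4 | (S)-4-isopropylcyclohex-2-en-1-one ((S)-cryptone) | CC(C)[C@@H]1CCC(=O)C=C1 | intermediate
5 | (E)-1-methoxy-3-(trimethylsilyloxy)buta-1,3-diene (Danishefsky's diene) | CO/C=C/C(=C)O[Si](C)(C)C | starting material
6 | cis-fused cycloadduct (1R,2S,6S,7S); systematic: (4S,4aS,8S,8aR)-4-isopropyl-8-methoxy-6-(trimethylsilyloxy)-3,4,4a,5,8,8a-hexahydronaphthalen-1(2H)-one | CC(C)[C@@H]1CCC(=O)[C@H]2[C@@H](OC)C=C(O[Si](C)(C)C)C[C@@H]12 | intermediate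
7 | (1R,2S,6S,7S,10R)-spiro-epoxide of 6 (oxirane at C-10; its CH2 = C-14 on the isopropyl face, O on the C-2 face) | CC(C)[C@@H]1CC[C@]3(CO3)[C@H]2[C@@H](OC)C=C(O[Si](C)(C)C)C[C@@H]12 | intermediate
8 | (1S,6S,7S,10R)-epoxy enone: C-10 spiro-oxirane, ring B C-2H=C-3H–C-4(=O)–C-5H2, H-1/H-6 cis | CC(C)[C@@H]1CC[C@]3(CO3)[C@H]2C=CC(=O)C[C@@H]12 | intermediate
9 | (1S,6R,7S,10R)-dienyl triflate: ring B C-2=C-3 and C-4(OSO2CF3)=C-5 | CC(C)[C@@H]1CC[C@]3(CO3)[C@H]2C=CC(OS(=O)(=O)C(F)(F)F)=C[C@@H]12 | intermediate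
10 | (1S,6R,7S,10R)-2-(trimethylsilyl)ethyl dienoate: ring B C-2=C-3 and C-4(CO2CH2CH2SiMe3)=C-5 | CC(C)[C@@H]1CC[C@]3(CO3)[C@H]2C=CC(C(=O)OCC[Si](C)(C)C)=C[C@@H]12 | intermediate
11 | methoxy hydroperoxide: C-1 bears CH(OMe)OOH (both epimers), C-6 bears (E)-CH=C(CHO)CO2CH2CH2SiMe3 | CC(C)[C@@H]1CC[C@]3(CO3)[C@@H](C(OC)OO)[C@H]1/C=C(\C=O)C(=O)OCC[Si](C)(C)C | intermediate
12 | (1S,6R,7S,10R)-aldehyde diester: C-1 CO2Me, C-6 (E)-CH=C(CHO)CO2CH2CH2SiMe3 with CHO cis to C-6 | CC(C)[C@@H]1CC[C@]3(CO3)[C@@H](C(=O)OC)[C@H]1/C=C(\C=O)C(=O)OCC[Si](C)(C)C | intermediate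
13 | (1S,6R,7S,10R)-hydroxy diester: 12 with CH2OH in place of CHO | CC(C)[C@@H]1CC[C@]3(CO3)[C@@H](C(=O)OC)[C@H]1/C=C(\CO)C(=O)OCC[Si](C)(C)C | intermediate
14 | (1S,6R,7S,10R)-epoxy lactone: cis-fused seven-membered lactone C-2(=O)–O–C-3H2–C-4(CO2CH2CH2SiMe3)=C-5H, C-10 spiro-oxirane | CC(C)[C@@H]1CC[C@]3(CO3)[C@H]2C(=O)OCC(C(=O)OCC[Si](C)(C)C)=C[C@@H]12 | intermediate
15 | (2-bromoethoxy)(tert-butyl)dimethylsilane | CC(C)(C)[Si](C)(C)OCCBr | starting material
16 | triphenylphosphine | c1ccc(cc1)P(c1ccccc1)c1ccccc1 | starting material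
17 | [2-(tert-butyldimethylsilyloxy)ethyl]triphenylphosphonium bromide | CC(C)(C)[Si](C)(C)OCC[P+](c1ccccc1)(c1ccccc1)c1ccccc1.[Br-] | intermediate
18 | [2-(tert-butyldimethylsilyloxy)ethylidene]triphenylphosphorane | CC(C)(C)[Si](C)(C)OCC=P(c1ccccc1)(c1ccccc1)c1ccccc1 | intermediate
19 | [3-(tert-butyldimethylsilyloxy)-1-methoxy-1-oxopropan-2-yl]triphenylphosphonium chloride | COC(=O)C(CO[Si](C)(C)C(C)(C)C)[P+](c1ccccc1)(c1ccccc1)c1ccccc1.[Cl-] | intermediate
20 | methyl 3-(tert-butyldimethylsilyloxy)-2-(triphenylphosphoranylidene)propanoate | COC(=O)C(CO[Si](C)(C)C(C)(C)C)=P(c1ccccc1)(c1ccccc1)c1ccccc1 | intermediate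
21 | 2-bromoprop-2-en-1-ol | OCC(Br)=C | starting material
22 | (2-bromoallyloxy)(tert-butyl)dimethylsilane | CC(C)(C)[Si](C)(C)OCC(Br)=C | intermediate
23 | acrolein (prop-2-enal) | C=CC=O | starting material
24 | (E)-4-[(tert-butyldimethylsilyloxy)methyl]penta-2,4-dienal | CC(C)(C)[Si](C)(C)OCC(=C)/C=C/C=O | intermediate
25 | methyl (2E,4E)-2,6-bis[(tert-butyldimethylsilyloxy)methyl]hepta-2,4,6-trienoate | COC(=O)/C(CO[Si](C)(C)C(C)(C)C)=C/C=C/C(=C)CO[Si](C)(C)C(C)(C)C | intermediate
26 | methyl (E)-3-[(1R,6R)-6-acetyl-3-{[(tert-butyldimethylsilyl)oxy]methyl}cyclohex-2-en-1-yl]-2-{[(tert-butyldimethylsilyl)oxy]methyl}prop-2-enoate (acetyl cis to the chain) | COC(=O)/C(=C/[C@H]2C=C(CO[Si](C)(C)C(C)(C)C)CC[C@H]2C(C)=O)CO[Si](C)(C)C(C)(C)C | intermediate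
27 | methyl (E)-3-[(1R,6R)-3-{[(tert-butyldimethylsilyl)oxy]methyl}-6-(prop-1-en-2-yl)cyclohex-2-en-1-yl]-2-{[(tert-butyldimethylsilyl)oxy]methyl}prop-2-enoate | COC(=O)/C(=C/[C@H]2C=C(CO[Si](C)(C)C(C)(C)C)CC[C@H]2C(C)=C)CO[Si](C)(C)C(C)(C)C | intermediate
28 | methyl (E)-3-[(1R,6S)-3-{[(tert-butyldimethylsilyl)oxy]methyl}-6-isopropylcyclohex-2-en-1-yl]-2-{[(tert-butyldimethylsilyl)oxy]methyl}prop-2-enoate | COC(=O)/C(=C/[C@H]2C=C(CO[Si](C)(C)C(C)(C)C)CC[C@H]2C(C)C)CO[Si](C)(C)C(C)(C)C | intermediate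
29 | (E)-3-[(1R,6S)-3-{[(tert-butyldimethylsilyl)oxy]methyl}-6-isopropylcyclohex-2-en-1-yl]-2-{[(tert-butyldimethylsilyl)oxy]methyl}prop-2-enoic acid | OC(=O)/C(=C/[C@H]2C=C(CO[Si](C)(C)C(C)(C)C)CC[C@H]2C(C)C)CO[Si](C)(C)C(C)(C)C | intermediate
30 | protected target: C-14 ester of the (1S,6R,7S,10R)-10-hydroxy lactone (C-15 as 2-(trimethylsilyl)ethyl ester) with acid 29 (both CH2OH groups as TBS ethers) | CC(C)[C@@H]1CC[C@](O)(COC(=O)/C(=C/[C@H]2C=C(CO[Si](C)(C)C(C)(C)C)CC[C@H]2C(C)C)CO[Si](C)(C)C(C)(C)C)[C@H]2C(=O)OCC(C(=O)OCC[Si](C)(C)C)=C[C@@H]12 | intermediate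
31 | CNP0361406.6: C-14 ester of the (1S,6R,7S,10R)-10-hydroxy lactone acid with (E)-2-(hydroxymethyl)-3-[(1R,6S)-3-(hydroxymethyl)-6-isopropylcyclohex-2-en-1-yl]prop-2-enoic acid | CC(C)[C@@H]1CC[C@](O)(COC(=O)/C(=C/[C@H]2C=C(CO)CC[C@H]2C(C)C)CO)[C@H]2C(=O)OCC(C(=O)O)=C[C@@H]12 | target

## Step count and risks

Total steps: 18. Longest linear sequence: 9 steps (for example 21 → 22 → 24 → 25 → 26 → 27 → 28 → 29 → 30 → 31; the branch 1 → 14 → 30 → 31 is also 9).

Steps most likely to fail:

Step 2 (thermal Diels–Alder on a β-hindered cyclohexenone). Fallback, setting out from 4: use the far more reactive (E)-1-(dimethylamino)-3-(tert-butyldimethylsilyloxy)buta-1,3-diene (PhMe, 60 °C) to give the amino cycloadduct F1. Its ketone is epoxidised as in step 3 (ClCH2I, MeLi·LiBr) to the amino spiro-epoxide F2. N-methylation (MeI) followed by Bu4NF generates the enolate, which expels trimethylamine and rejoins the route at enone 8.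

Step 6 (end-differentiating ozonolysis; the formyl acrylate may isomerise under Et3N). Fallback, setting out from 10: ozonolysis with neutral PPh3 work-up gives the dialdehyde F3. One equivalent of LiAlH(OtBu)3 at −78 °C reduces only the unhindered, more electrophilic conjugated aldehyde, and the alcohol closes onto the hindered C-2 aldehyde to give the lactol F4. Oxidation with Ag2CO3 on Celite (PhH, reflux) rejoins the route at lactone 14.

Step 13 (catalytic asymmetric Diels–Alder of an electron-poor trienoate; the facial sense rests on the catalyst model). Fallback, setting out from 25: an auxiliary-controlled cycloaddition with (S)-3-acryloyl-4-benzyloxazolidin-2-one (Et2AlCl, CH2Cl2, −78 °C; endo, α-Si face) gives the imide cycloadduct F5. MeNHOMe·HCl/AlMe3 converts it to the Weinreb amide F6, and MeMgBr (THF, −78 → 0 °C) rejoins the route at ketone 26.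

Further compounds

F1 | step 2 | amino cycloadduct: 2-dimethylamino analogue of 6 with a tert-butyldimethylsilyl enol ether, same stereochemistry as 6 | CC(C)[C@@H]1CCC(=O)[C@H]2[C@@H](N(C)C)C=C(O[Si](C)(C)C(C)(C)C)C[C@@H]12
F2 | step 2 | amino spiro-epoxide: C-10 oxirane of F1, configured as in 7 | CC(C)[C@@H]1CC[C@]3(CO3)[C@H]2[C@@H](N(C)C)C=C(O[Si](C)(C)C(C)(C)C)C[C@@H]12
F3 | step 6 | dialdehyde: C-1 CHO, C-6 (E)-CH=C(CHO)CO2CH2CH2SiMe3, C-10 spiro-oxirane | CC(C)[C@@H]1CC[C@]3(CO3)[C@@H](C=O)[C@H]1/C=C(\C=O)C(=O)OCC[Si](C)(C)C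
F4 | step 6 | lactol: 14 with C-2 as CH(OH), both epimers | CC(C)[C@@H]1CC[C@]3(CO3)[C@H]2C(O)OCC(C(=O)OCC[Si](C)(C)C)=C[C@@H]12
F5 | step 13 | imide cycloadduct: 26 with C(=O)–[(S)-4-benzyl-2-oxooxazolidin-3-yl] in place of acetyl | COC(=O)/C(=C/[C@H]2C=C(CO[Si](C)(C)C(C)(C)C)CC[C@H]2C(=O)N3[C@@H](Cc4ccccc4)COC3=O)CO[Si](C)(C)C(C)(C)C
F6 | step 13 | Weinreb amide: 26 with C(=O)N(OMe)Me in place of acetyl | COC(=O)/C(=C/[C@H]2C=C(CO[Si](C)(C)C(C)(C)C)CC[C@H]2C(=O)N(C)OC)CO[Si](C)(C)C(C)(C)C
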